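Remark on the chemistry: the chiral sulfoxide–oxazoline ligand is assumed to be obtainable in either enantiomeric form, and the form that leads to the 3S lactone 5 is used; 7 may form as an E/Z mixture, which step 4 makes irrelevant.

## Structural features

The target is a 3,4-dihydroisocoumarin in which benzene ring A is fused through the C4a–C8a bond to the six-membered lactone ring B (C1 carbonyl, O2, C3, C4). Ring A carries a methoxy group at C6 and a free phenol at C8; the phenol lies peri to the C1 carbonyl and is hydrogen-bonded to it, while C5 and C7 are unsubstituted. C3 bears an unbranched chain of eleven carbons (C1' to C11') that ends in a primary alcohol. C3 is the only stereocentre (R); it is an oxygen-bearing carbon between two methylene groups, C4 and C1', with no neighbouring stereocentre or polar group from which its configuration could be relayed. The fragile elements are the lactone (strong nucleophiles, hydride), the free phenol (oxidants), the C3–O2 bond whenever C3 is allylic (ionisation, hydrogenolysis) and, in any ring-opened precursor, an electron-rich benzoic acid flanked by two ortho substituents (decarboxylation). The real difficulty is therefore absolute stereocontrol at an isolated secondary C–O centre, with the differentiation of the two phenolic oxygens (O6 methylated, O8 free) as a second, smaller problem. The key step exploits the fact that C3 becomes an allylic methylene as soon as C1'=C2' is a double bond, while the carboxyl group on C8a is placed to deliver its oxygen to C3 and so close ring B as a six-membered ring.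

## Logic of the disconnections

10 back to 8 (through 9). The only change is at O8, where the O–H bond is replaced by O–CH3. The phenol must be masked during the lithiation and above all during the quinone-mediated oxidation. A methyl ether is the smallest mask and makes the two ring oxygens alike, which keeps the aromatic starting material simple. The forward step must tell O8 from O6; the peri relation of O8 to the C1 carbonyl allows this with a chelating boron Lewis acid, which must spare the lactone, C3 and the primary alcohol.

8 back to 7. The C1'–C2' single bond is traced to a double bond. Nothing is gained in atom count, but the unsaturation is the trace of an alkene-based fragment union. The forward step must saturate a disubstituted alkene without hydrogenolysis of the allylic C3–O2 bond. The spatial arrangement at C3 is unchanged; only the descriptor switches from S to R, because the saturated chain ranks below C4.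

7 back to 5 and 6. The C1'=C2' double bond is cut. This separates the chiral bicyclic core from an achiral commercial chain that brings nine methylene groups and the terminal alcohol without protection. It leaves on the core exactly the vinyl group that the ring-forming step produces. The forward metathesis must favour the cross product over the homodimer of 6 and must not move the double bond.

5 back to 4. The O2–C3 bond is cut. This one disconnection opens ring B and removes the only stereocentre, leaving an achiral benzoic acid whose future C3 is an ordinary allylic methylene next to a terminal alkene. The forward step must cleave one C–H bond at that methylene, form the C–O bond at the internal end of the allyl unit, and do so on one face under catalyst control. The substitution pattern of 4 helps: both positions ortho to the carboxyl group are occupied, both phenolic oxygens are methyl ethers, and there is only one allylic position.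

4 back to 1 and 2 (through 3). The bond between the benzylic carbon (future C4) and the future C3 is cut. The benzylic methyl group of 1 is acidified by the ortho carboxylate and is the natural nucleophile, and 2 supplies the remaining three carbons with the terminal alkene in place. Starting from the free acid gives 4 in one operation and avoids hydrolysing a doubly ortho-substituted benzoate. The forward step needs deprotonation at the methyl group and not on the ring, and alkylation at carbon and not at the carboxylate oxygen.

## Other disconnections considered

Alternative 1: The cut is the C4a–C8a bond of ring A, so that the arene is traced to the open-chain triketo ester A1, methyl (9R)-9,20-bis(tert-butyldimethylsilyloxy)-3,5,7-trioxoicosanoate, which already carries the stereocentre as a silyl ether. In the forward key step a mild base would let the C2 methylene add to the C7 ketone; loss of water and enolisation would give the resorcylate A2, methyl 2-[(2R)-2,13-bis(tert-butyldimethylsilyloxy)tridecyl]-4,6-dihydroxybenzoate.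
- In its favour: the reaction follows the polyketide logic by which such rings arise in nature. The stereocentre would be made earlier by a mature method, for example asymmetric hydrogenation of a β-keto ester. The two phenols of A2 differ in hydrogen bonding, so the para hydroxyl could be methylated selectively and no late ether cleavage would be needed. On reliability of stereocontrol and on avoiding the final Lewis-acid step this alternative is the better of the two.
- Against it: A1 is a tetracarbonyl compound with several cyclisation modes open to it (carbon acylation towards an acylphloroglucinol, oxygen cyclisation to a 4-hydroxy-2-pyranone). The C9 silyloxy group is β to the C7 ketone, which invites base-induced elimination and loss of the stereocentre. A1 must be assembled by polyanion acylation with a chiral acyl donor that itself needs several steps. After A2, selective methylation, removal of two silyl groups and lactonisation would still follow.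
- Comparison: the alternative builds ring A, which the chosen plan buys, and leaves ring B to a routine lactonisation. Mechanistically it trades a catalyst-controlled C–H functionalisation of unproven enantioselectivity for carbonyl condensations of known type but delicate regiochemistry. In step economy it is expected to need about twice as many operations.

Alternative 2: The cuts are C4a–C5 and C8–C8a, which trace ring A to a [4+2] addition between the bromo lactone A3, (6R)-3-bromo-6-[11-(tert-butyldimethylsilyloxy)undecyl]-5,6-dihydro-2H-pyran-2-one, and the Brassard diene A4, 1,3-dimethoxy-1-(trimethylsilyloxy)buta-1,3-diene. In the forward key step the methylene terminus of A4 would bond to the β-carbon of A3 and the ketene acetal carbon to the brominated α-carbon. Loss of hydrogen bromide and of methanol from the adduct would aromatise it to A5, (3R)-3-[11-(tert-butyldimethylsilyloxy)undecyl]-8-hydroxy-6-methoxy-3,4-dihydroisochromen-1-one.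
- In its favour: ring A would appear with O6 methylated and O8 free in one step, so no selective demethylation is needed; here the alternative is better than the chosen plan. The stereocentre would be set beforehand by a dependable asymmetric allylation and only carried through the key step, which is again better in terms of risk. A single desilylation would finish the synthesis.
- Against it: an α-bromo unsaturated δ-lactone is a dienophile of modest reactivity that is likely to need heating, which the moisture- and heat-sensitive A4 tolerates poorly. The regiochemistry rests on polarisation alone. A3 itself would take about five steps (aldehyde formation from a monoprotected diol, asymmetric allylation, acryloylation, ring-closing metathesis, bromination–dehydrobromination).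
- Comparison: the alternative again constructs ring A onto a preformed ring B, whereas the chosen plan closes ring B on a purchased arene. Its key step is a pericyclic reaction with good analogy, against a metal-catalysed step without direct analogy. It would be longer by about three steps.

Alternative 3: The disconnection removes the ring oxygen: the C1–O2 and O2–C3 bonds are cut and ring B is traced to the five-membered ketone ring of the racemic indanone A6, 2-(11-hydroxyundecyl)-5,7-dimethoxy-2,3-dihydro-1H-inden-1-one. In the forward key step a Baeyer–Villiger monooxygenase, with its reduced nicotinamide cofactor and oxygen, would oxidise the 2R enantiomer of A6 while the other enantiomer racemises through the enol. Migration of the alkyl-bearing C2 with retention would give A7, (3R)-3-(11-hydroxyundecyl)-6,8-dimethoxy-3,4-dihydroisochromen-1-one, which is the same compound as 8.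
- In its favour: ring B and the stereocentre are formed together from a racemate, as in the chosen plan. The oxidant is air. A6 needs only attachment of the chain at C2 of a simple indanone (two or three steps), and no alkene has to be reduced afterwards. In step count the alternative is at least the equal of the chosen plan, and in reagents it is the cleaner.
- Against it: the innate migratory preference in an indanone with an electron-rich aryl group is for aryl migration, which leads to a 3,4-dihydrocoumarin, so the enzyme would have to reverse it. The ketone is shielded by the peri methoxy group and carries a long lipophilic chain, so acceptance by the active site and solubility in water are open questions. Racemisation has to outrun oxidation of the slow enantiomer at a pH that the lactone survives. A given enzyme offers one enantiomeric series only.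
- Comparison: both plans rely on a catalyst–substrate match that has not been demonstrated. The chosen plan uses a small-molecule catalyst whose ligand can be varied and inverted at will, and an acid precursor made in one step. That is why it is preferred, but the difference is one of degree and not of principle.

Key step: step 2

## Route

Step 1
Reactants: 1 2,4-dimethoxy-6-methylbenzoic acid; 2 allyl bromide (3-bromoprop-1-ene)
Product: 4 2-(but-3-en-1-yl)-4,6-dimethoxybenzoic acid, via lithium 2-(lithiomethyl)-4,6-dimethoxybenzoate 3 (not isolated)
Conditions: LiN(iPr)2 (2.2 equiv), THF, −78 to 0 °C; then 2 (1.1 equiv), −78 °C to rt; cold aq. HCl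
Reagents that add atoms: allyl bromide (2), C=CCBr
Why: Lateral lithiation of an ortho-toluic acid as its dianion followed by C-alkylation; the carboxylate acidifies the benzylic methyl group, both methoxy groups are meta to it and do not oppose the anion, and the lithium carboxylate is too poor a nucleophile in THF at low temperature to compete with the benzylic carbanion for 2.

Step 2
Reactants: 4 2-(but-3-en-1-yl)-4,6-dimethoxybenzoic acid
Product: 5 (3S)-3-ethenyl-6,8-dimethoxy-3,4-dihydroisochromen-1-one
Conditions: Pd(OAc)2 (10 mol%), chiral aryl sulfoxide–oxazoline ligand (10 mol%), 2,6-dimethyl-1,4-benzoquinone (1.5 equiv), toluene, 45 °C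
Reagents that add atoms: none
Why: Proposed new method: Pd(OAc)2 and the acid 4 form a ligated divalent palladium carboxylate that binds the terminal alkene and removes one hydrogen from the only allylic methylene (the future C3), giving a π-allyl palladium species with the tethered benzoate as its counter-ion. The quinone, acting as a π-acidic ligand, then induces C–O bond formation between the carboxylate oxygen and the internal allyl carbon and afterwards reoxidises zerovalent palladium to the divalent state, ending as the hydroquinone. Ring B closes in a 6-exo mode with the vinyl group outside the ring; attack at the terminal allyl carbon would require an eight-membered lactone containing an E alkene and should not compete. The closest known reaction type is the allylic C–H oxidation of terminal alkenes with divalent palladium and sulfoxide ligands, which is enantioselective with this ligand class when a benzylic alcohol cyclises to a 3-vinylisochroman and is known without asymmetric induction for carboxylic acids; the new element is asymmetric induction with a carboxylic acid as the nucleophile. The C3 stereocentre is set by the ligand alone: the two diastereomeric π-allyl complexes can interconvert by π–σ–π isomerisation through the unsubstituted terminus, and the sulfoxide sulfur and the oxazoline substituent decide which allyl face receives the carboxylate, the ligand enantiomer being the one that leads to 3S (the spatial arrangement of the 3R target, because vinyl outranks C4). The step needs C–H cleavage to win over oxypalladation, over ring palladation and over oxidation of the arene; 4 secures this by having a single allylic position, no free position ortho to the carboxyl group, both phenolic oxygens methylated, and only seven- or eight-membered rings on offer for direct attack of the carboxylate on the alkene.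

Step 3
Reactants: 5 (3S)-3-ethenyl-6,8-dimethoxy-3,4-dihydroisochromen-1-one; 6 undec-10-en-1-ol
Product: 7 (3S)-3-[(1E)-11-hydroxyundec-1-en-1-yl]-6,8-dimethoxy-3,4-dihydroisochromen-1-one (E isomer expected to predominate)
Conditions: second-generation Grubbs catalyst (5 mol%), 6 (3 equiv), CH2Cl2, 40 °C
Reagents that add atoms: undec-10-en-1-ol (6), OCCCCCCCCCC=C
Why: Olefin cross-metathesis between a rapidly homodimerising terminal alkene (6, in excess; its homodimer remains a competent partner) and a branched, allylically oxygenated alkene that homodimerises slowly (5), a pairing that should favour the cross product with loss of ethene. C3 is not touched and stays S because the alkenyl group still outranks C4.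

Step 4
Reactants: 7 (3S)-3-[(1E)-11-hydroxyundec-1-en-1-yl]-6,8-dimethoxy-3,4-dihydroisochromen-1-one
Product: 8 (3R)-3-(11-hydroxyundecyl)-6,8-dimethoxy-3,4-dihydroisochromen-1-one
Conditions: TsNHNH2 (excess), NaOAc, DME–H2O, reflux
Reagents that add atoms: none
Why: Diimide reduction: concerted syn transfer of two hydrogens from HN=NH made in the flask saturates the disubstituted alkene without a metal surface, so the allylic C3–O2 bond cannot be hydrogenolysed and the arene and lactone are left alone. C3 is not involved; only its descriptor becomes R because the saturated chain ranks below C4.

Step 5
Reactants: 8 (3R)-3-(11-hydroxyundecyl)-6,8-dimethoxy-3,4-dihydroisochromen-1-one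
Product: 10 (3R)-8-hydroxy-3-(11-hydroxyundecyl)-6-methoxy-3,4-dihydroisochromen-1-one, via (3R)-8-(dichloroboryloxy)-3-[11-(dichloroboryloxy)undecyl]-6-methoxy-3,4-dihydroisochromen-1-one 9 (not isolated)
Conditions: BCl3 (3 equiv), CH2Cl2, −78 to 0 °C; then H2O
Reagents that add atoms: none
Why: Chelation-directed Lewis-acid ether cleavage: BCl3 bridges the lactone carbonyl and the peri O8 in a six-membered chelate, so chloride removes only that methyl group while the remote 6-methoxy group stays. The primary alcohol is held as its dichloroborinate at low temperature and is freed, like the phenol, on hydrolysis; C3 is untouched.

## Compound list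

1 | 2,4-dimethoxy-6-methylbenzoic acid | COc1cc(C)c(C(=O)O)c(OC)c1 | starting material
2 | allyl bromide (3-bromoprop-1-ene) | C=CCBr | starting material
3 | lithium 2-(lithiomethyl)-4,6-dimethoxybenzoate | [Li]Cc1cc(OC)cc(OC)c1C(=O)O[Li] | intermediate (not isolated)
4 | 2-(but-3-en-1-yl)-4,6-dimethoxybenzoic acid | COc1cc(OC)c(C(=O)O)c(CCC=C)c1 | intermediate
5 | (3S)-3-ethenyl-6,8-dimethoxy-3,4-dihydroisochromen-1-one | COc1cc(OC)c2c(c1)C[C@@H](C=C)OC2=O | intermediate
6 | undec-10-en-1-ol | OCCCCCCCCCC=C | starting material
7 | (3S)-3-[(1E)-11-hydroxyundec-1-en-1-yl]-6,8-dimethoxy-3,4-dihydroisochromen-1-one | COc1cc(OC)c2c(c1)C[C@@H](/C=C/CCCCCCCCCO)OC2=O | intermediate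
8 | (3R)-3-(11-hydroxyundecyl)-6,8-dimethoxy-3,4-dihydroisochromen-1-one | COc1cc(OC)c2c(c1)C[C@@H](CCCCCCCCCCCO)OC2=O | intermediate
9 | (3R)-8-(dichloroboryloxy)-3-[11-(dichloroboryloxy)undecyl]-6-methoxy-3,4-dihydroisochromen-1-one | COc1cc(OB(Cl)Cl)c2c(c1)C[C@@H](CCCCCCCCCCCOB(Cl)Cl)OC2=O | intermediate (not isolated)
10 | (3R)-8-hydroxy-3-(11-hydroxyundecyl)-6-methoxy-3,4-dihydroisochromen-1-one | COc1cc(O)c2c(c1)C[C@@H](CCCCCCCCCCCO)OC2=O | target

## Step count and least certain steps

Total step count: 5. Longest linear sequence: 5 steps (1 to 4 to 5 to 7 to 8 to 10); 2 and 6 are purchased.

Step 2 (key step, the new method). Several processes could defeat it: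
- poor facial selectivity in C–O bond formation, because a carboxylate binds and attacks differently from the alkoxide for which this ligand class is established and may also attack from outside the coordination sphere;
- erosion of enantiopurity by re-ionisation of the allylic lactone by zerovalent palladium before it is reoxidised;
- β-hydride elimination towards the benzylic methylene;
- decarboxylative palladation of the electron-rich, doubly ortho-substituted benzoic acid;
- migration of the terminal double bond.

The fallback uses known chemistry only. It sets out from 1 and passes through the same dilithio species 3. This is acylated in THF at −78 °C with commercial oxacyclotridecan-2-one; an excess of 3 is used because the product ketone is deprotonated as it forms, which also shields it from a second addition. Ring opening of the lactone should give 2-(13-hydroxy-2-oxotridecyl)-4,6-dimethoxybenzoic acid F1 with the chain and its free alcohol complete. Acid-catalysed cyclodehydration (TsOH, toluene, reflux with removal of water) should give 3-(11-hydroxyundecyl)-6,8-dimethoxy-1H-isochromen-1-one F2. Enantioselective hydrogenation of the C3=C4 bond of F2 is a known reaction type for 3-substituted isocoumarins. It would use a chiral ruthenium N-heterocyclic carbene–diamine catalyst (from Ru(2-methylallyl)2(cod), a chiral imidazolinium salt, KOtBu and a chiral 1,2-diamine, under H2), with the catalyst enantiomer chosen for 3R. This should give 8, where the route is rejoined before step 5; steps 3 and 4 are then not needed.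

Step 3. Homodimerisation of 6 may outrun the cross reaction, initiation at the branched alkene next to the lactone oxygen may be slow, and ruthenium hydride species may cause double-bond migration, which would alter the chain length or move the alkene towards C3. The fallback sets out from 5 and replaces metathesis by an sp3–sp3 coupling. Hydroboration of the vinyl group with 9-BBN (THF, rt; the lactone is inert) should give (3R)-3-[2-(9-borabicyclo[3.3.1]nonan-9-yl)ethyl]-6,8-dimethoxy-3,4-dihydroisochromen-1-one F5. B-alkyl Suzuki–Miyaura coupling of F5 with commercial 9-bromononan-1-ol (Pd(OAc)2, PCy3, K3PO4·H2O, THF, rt) should give 8 directly, so the route is rejoined at 8 and step 4 is not needed.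

Step 1. Deprotonation may be incomplete at the methyl group or may occur on the ring at the position between the two methoxy groups, and some O-allylation of the carboxylate or double alkylation is conceivable. The fallback sets out from 1 and uses the ester-stabilised monoanion instead. O-Methylation (MeI, K2CO3, DMF) gives methyl 2,4-dimethoxy-6-methylbenzoate F3. Lateral lithiation with LiN(iPr)2 in THF at −78 °C and alkylation with 2 give methyl 2-(but-3-en-1-yl)-4,6-dimethoxybenzoate F4. Hydrolysis of the hindered ester (KOH, DMSO–H2O, 90 °C, then cold acid) returns to the route at 4.

Step 5. Over-reaction may cleave the 6-methyl ether as well, the primary dichloroborinate may be converted to the alkyl chloride if the mixture warms, and hydrolysis of the boron chelate may be incomplete. The fallback sets out from 8 and masks the alcohol first. Acetylation (Ac2O, pyridine) gives 11-[(3R)-6,8-dimethoxy-1-oxo-3,4-dihydro-1H-isochromen-3-yl]undecyl acetate F6. BCl3 in CH2Cl2 at −78 to 0 °C then gives 11-[(3R)-8-hydroxy-6-methoxy-1-oxo-3,4-dihydro-1H-isochromen-3-yl]undecyl acetate F7. Mild methanolysis (K2CO3, MeOH, rt, acidic work-up so that any opened lactone recloses; the C3–O bond is never broken) arrives at 10.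

## Further compounds

F1 | step 2 | 2-(13-hydroxy-2-oxotridecyl)-4,6-dimethoxybenzoic acid | COc1cc(OC)c(C(=O)O)c(CC(=O)CCCCCCCCCCCO)c1
F2 | step 2 | 3-(11-hydroxyundecyl)-6,8-dimethoxy-1H-isochromen-1-one | COc1cc(OC)c2c(c1)C=C(CCCCCCCCCCCO)OC2=O
F3 | step 1 | methyl 2,4-dimethoxy-6-methylbenzoate | COC(=O)c1c(C)cc(OC)cc1OC
F4 | step 1 | methyl 2-(but-3-en-1-yl)-4,6-dimethoxybenzoate | COC(=O)c1c(CCC=C)cc(OC)cc1OC
F5 | step 3 | (3R)-3-[2-(9-borabicyclo[3.3.1]nonan-9-yl)ethyl]-6,8-dimethoxy-3,4-dihydroisochromen-1-one | COc1cc(OC)c2c(c1)C[C@@H](CCB3C4CCCC3CCC4)OC2=O
F6 | step 5 | 11-[(3R)-6,8-dimethoxy-1-oxo-3,4-dihydro-1H-isochromen-3-yl]undecyl acetate | COc1cc(OC)c2c(c1)C[C@@H](CCCCCCCCCCCOC(C)=O)OC2=O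
F7 | step 5 | 11-[(3R)-8-hydroxy-6-methoxy-1-oxo-3,4-dihydro-1H-isochromen-3-yl]undecyl acetate | COc1cc(O)c2c(c1)C[C@@H](CCCCCCCCCCCOC(C)=O)OC2=O
A1 | alternative 1 | methyl (9R)-9,20-bis(tert-butyldimethylsilyloxy)-3,5,7-trioxoicosanoate | COC(=O)CC(=O)CC(=O)CC(=O)C[C@@H](CCCCCCCCCCCO[Si](C)(C)C(C)(C)C)O[Si](C)(C)C(C)(C)C
A2 | alternative 1 | methyl 2-[(2R)-2,13-bis(tert-butyldimethylsilyloxy)tridecyl]-4,6-dihydroxybenzoate | COC(=O)c1c(O)cc(O)cc1C[C@@H](CCCCCCCCCCCO[Si](C)(C)C(C)(C)C)O[Si](C)(C)C(C)(C)C
A3 | alternative 2 | (6R)-3-bromo-6-[11-(tert-butyldimethylsilyloxy)undecyl]-5,6-dihydro-2H-pyran-2-one | BrC1=CC[C@@H](CCCCCCCCCCCO[Si](C)(C)C(C)(C)C)OC1=O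
A4 | alternative 2 | 1,3-dimethoxy-1-(trimethylsilyloxy)buta-1,3-diene (Brassard diene; ketene acetal geometry immaterial, as that carbon becomes aromatic C8) | C=C(OC)C=C(OC)O[Si](C)(C)C
A5 | alternative 2 | (3R)-3-[11-(tert-butyldimethylsilyloxy)undecyl]-8-hydroxy-6-methoxy-3,4-dihydroisochromen-1-one | COc1cc(O)c2c(c1)C[C@@H](CCCCCCCCCCCO[Si](C)(C)C(C)(C)C)OC2=O
A6 | alternative 3 | 2-(11-hydroxyundecyl)-5,7-dimethoxy-2,3-dihydro-1H-inden-1-one (racemic) | COc1cc(OC)c2c(c1)CC(CCCCCCCCCCCO)C2=O
A7 | alternative 3 | (3R)-3-(11-hydroxyundecyl)-6,8-dimethoxy-3,4-dihydroisochromen-1-one (identical with 8) | COc1cc(OC)c2c(c1)C[C@@H](CCCCCCCCCCCO)OC2=O
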